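# Synthesis design for CNP0107857.3

## The problem

The target consists of two trans-2,3-diaryl-2,3-dihydrobenzofurans. Ring A has O1, C2 bearing 4-hydroxyphenyl, C3, and a benzo ring with 4-OH and a 6-[(E)-4-hydroxystyryl] arm. Ring B has O1', C2' bearing the catechol, C3' bearing 3,5-dihydroxyphenyl, and a benzo ring with 4'-OH. The two rings are joined by the sp3–sp2 bond C3–C6'.

There are four stereocentres in two trans pairs, (2R,3R) in ring A and (2S,3S) in ring B. Within a pair the C2 aryl group can steer what happens at C3, because trans is both the anti-addition outcome and the thermodynamic one. The two pairs are insulated from each other by an arene, so each ring needs its own source of absolute configuration, and the two sources must be of opposite sense.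

Both C3 carbons are diaryl-substituted methines. A carbon–carbon bond therefore has to be made twice at a hindered benzylic sp3 centre.

The sensitive features are the eight phenols (one catechol), the E-stilbene (acid, light, hydrogenation, electrophilic oxidants) and the benzylic C2–O bonds para to an oxygenated aryl group (ionisation in acid, quinone-methide opening in base).

The feature that opens the route is the mapping of ring B onto (2S)-eriodictyol. O1'–C7a', O1'–C2', the catechol on a 2S carbon, the oxygen at C4' and an oxygen handle at C6' are O1, C2, the 2-aryl group, 5-O and 7-O of the flavanone. The flavanone has one ring carbon too many (C4). A 1,2-shift of C4a from C4 to C3 expels that carbon as a carboxyl group on C3', exactly where the resorcinol ring must later be attached. Ring A shows the same pattern in the mirror-image series, with a 4-hydroxyphenyl group at C2.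

## Retrosynthesis

**Unmasking (37 ⇐ 36 ⇐ 35).** Five O–CH3 bonds and three O–SO2CH3 bonds are cut. The protecting pattern is dictated by the ring contraction. The oxygens on the benzo rings must remain donors (ethers), and the oxygens on the 2-aryl groups must be acceptors that are inert to the oxidant (mesylates). BBr3 is placed first, on 35, while the mesylated 2-aryl groups still disfavour ionisation of the C2–O bonds. Hydroxide is placed last, on 36, where each ring oxygen sits on a phenolate-bearing arene and is a poor leaving group for quinone-methide opening.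

**Fragment union (35 ⇐ 34 + 17).** The C3–C6' bond is cut. Cutting inside ring A (C2–O1 or C3–C3a) would keep ring B attached through the whole construction of ring A. The C3–C6' cut gives two halves of similar size that both descend from a flavanone by the same chemistry. The forward step is a nickel-catalysed reductive coupling of the redox-active ester 34 with aryl iodide 17. The aryl group must enter the C3 radical anti to the C2 aryl group.

**Ring A arm (34 ⇐ 33 ⇐ 32 ⇐ 30 + 31; 30 ⇐ 29 ⇐ 28).** The C6–vinyl bond is cut. The stilbene cannot meet trivalent iodine, so it is installed after the ring contraction. It is installed before the union so that no hydrogenolysis follows it and the final sequence stays short. The forward Suzuki–Miyaura coupling of triflate 30 with styrylboronate 31 must discriminate the triflate from the aryl mesylate.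

**Ring A contraction (28 ⇐ 25).** The C3–C3a bond of 28 is traced back to the C4–C4a bond of flavanone 25, in the mirror-image series of the key step. This turns a dihydrobenzofuran with two stereocentres into a flavanone with one.

**Ring A stereocentre (25 ⇐ 24 + 19; 24 ⇐ 22 ⇐ 21 ⇐ 20; 19 ⇐ 18).** The C2–aryl bond is cut. No chiral-pool flavanone has the 2R configuration, so C2 is set by rhodium-catalysed asymmetric 1,4-addition of boronic acid 19 to chromone 24. A chalcone cyclisation would be shorter on paper but has no reliable enantioselective version for this substitution. Chromone 24 comes from 2,4,6-trihydroxyacetophenone 20 via 21 and 22, and 19 from 4-hydroxyphenylboronic acid 18.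

**Ring B handle (17 ⇐ 16 ⇐ 15 ⇐ 14 ⇐ 13).** The C6'–I bond is traced back to the C6'–O bond of eriodictyol through boronate 16, triflate 15 and phenol 14. An iodide is chosen because it allows a near-equimolar cross-electrophile union. A boronic acid or organozinc would have to be used in excess.

**Resorcinol ring (13 ⇐ 9 + 10; 9 ⇐ 8 ⇐ 7).** The C3'–aryl bond is cut. The carboxyl group left by the ring contraction is the natural radical precursor. The forward step is a decarboxylative Negishi-type arylation of ester 9 with the zinc reagent from bromide 10, trans to the C2' aryl group.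

**Key disconnection (7 ⇐ 4).** C3'–C3a' is cut while C4–C4a is re-formed, so the dihydrobenzofuran ester 7 becomes flavanone 4. Neighbouring ways to build ring B, such as carbene C–H insertion or phenol–stilbene oxidative coupling, would need a new asymmetric step. Here C2' is bought with the starting material and C3' follows from it.

**Protection of the chiral pool (4 ⇐ 3 ⇐ 2 ⇐ 1).** Three O–C and O–S bonds are cut back to (2S)-eriodictyol 1. The order is benzyl on the most acidic 7-OH, mesyl on the catechol, methyl on the hydrogen-bonded 5-OH. Each step must leave the base-labile C2 centre alone.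

## Roads not taken

**Alternative 1: benzannulation of a cyclobutenone with an ynol ether to make the benzo ring of ring A.** The cut removes C3a–C7a, C4–C5 and C7–C7a. Heating 3-[(E)-4-methoxystyryl]cyclobutenone A1 with the triisopropylsilyl ynol ether A2 (a Danheiser benzannulation) would give the fully substituted resorcinol monosilyl ether A3. Ring A would then be closed by forming O1–C2 at the anisyl carbinol.

- *Merits.* The styryl arm and the oxygenation pattern arrive in one step with fixed regiochemistry. The two ring oxygens of A3 are related by symmetry, so either may close the furan. Closure through a p-methoxybenzyl cation is trans-selective under control of C3. On the styryl arm this road is better, since the plan adopted here spends three steps (hydrogenolysis, triflation, Suzuki–Miyaura coupling) on it.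
- *Weak points.* A2 must already carry ring B and both acyclic stereocentres of ring A. The usual route to an ynol ether, from an ester through an ynolate, puts strong base on a carbon that is α-aryl and β-silyloxy. Epimerisation and β-elimination are both expected. The C3–C6' bond still has to be made, now in an open chain with no ring to direct it.
- *Comparison.* The adopted plan takes C2 from flavanones and lets a ring set C3. It pays with more functional-group steps but avoids a long asymmetric synthesis of A2.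

**Alternative 2: ruthenium-catalysed [2+2+2] assembly of the benzo ring and furan of ring B.** The cut removes C3a'–C7a', C4'–C5' and C6'–C7'. Cp*RuCl(cod) would join diyne A4 (ethynyl ether and silylalkyne ends) with the ring A alkyne A5 to give A6, which carries trimethylsilyl at C4'.

- *Merits.* Arene, dihydrofuran and the C3–C6' link are formed in one step. The C3–C6' bond is prepared as an sp3–sp bond, so no radical arylation is needed. The meta relation of the silyl group and the ring A substituent matches the usual preference of this catalyst. This road is clearly more convergent at the end. The adopted plan needs five steps to turn the eriodictyol oxygen into the same bond.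
- *Weak points.* The secondary benzylic ethynyl ether of A4 has a β-hydrogen and is prone to retro-ene loss of ketene near the reaction temperature. The C4' silyl group must become a hydroxyl, and an aryl–SiMe3 bond needs several steps for that. The anti diaryl diad of A4 must be made in an open chain, with a doubly activated propargylic C–H. A5 still requires a full enantioselective synthesis of ring A.
- *Comparison.* The adopted plan sets against the convergence of this road the fact that ring B's oxygen pattern and C2' configuration come with the starting material, and every step is of a known type.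

**Alternative 3: insertion of an alkoxyaryne into a stilbene oxide C–O bond.** The cut removes O1–C7a and C3–C3a of ring A. Fluoride would release the aryne from silyl triflate A7. The oxygen of trans-epoxide A8 would add to the aryne carbon remote from the methoxy group. The aryl anion would then bond to C3 to give bromide A9.

- *Merits.* This is the shortest conceivable route to ring A. Asymmetric epoxidation of E-stilbenes is well developed. The aryne polarisation places the methoxy group at C4. The bromide is a ready handle for the styryl arm. If the insertion worked it would replace about eight steps of the adopted ring A branch, and on step count it is better.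
- *Weak points.* An epoxide oxygen is a weak nucleophile toward arynes. The aryl anion is tethered through the departing oxygen, so it cannot attack C3 from the rear. The C3–C3a bond must form by front-side collapse or through a benzylic cation. Neither epoxide carbon supports a cation well, since one bears a meta-dioxygenated aryl and the other a triflyloxyphenyl group. Proton capture, three-component opening and wrong-carbon opening are therefore likely. A8 must contain a finished ring B with a carbon substituent at C6', so the ring B problem is untouched.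
- *Comparison.* The adopted plan is longer but rests on one ring contraction used twice and on couplings of established type.

Key step: step 4

Assumption: commercial (2S)-eriodictyol 1 is taken to be of high enantiomeric purity; a partly racemised lot would be upgraded by crystallisation at the stage of 4.

Assumption: the (R)-configured biaryl bisphosphine of step 16 is taken to deliver the 2R flavanone, in line with the known sense of arylrhodium addition to cyclic enones; if the sense on chromone 24 is opposite, the antipodal ligand is used.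

## Route

Step 1
Reactants: 1 (2S)-eriodictyol, (2S)-2-(3,4-dihydroxyphenyl)-5,7-dihydroxychroman-4-one
Product: 2 (2S)-7-(benzyloxy)-2-(3,4-dihydroxyphenyl)-5-hydroxychroman-4-one
Conditions: BnOH, PPh3, DIAD, THF, 0 °C to rt
Reagents that add atoms: benzyl alcohol, OCc1ccccc1
Why: Mitsunobu etherification; the 7-OH is a vinylogous acid and the most acidic phenol, so it is the one alkylated, and the absence of free base keeps the C2 centre from opening to the chalcone.

Step 2
Reactants: 2 (2S)-7-(benzyloxy)-2-(3,4-dihydroxyphenyl)-5-hydroxychroman-4-one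
Product: 3 (2S)-7-(benzyloxy)-5-hydroxy-2-[3,4-bis(methylsulfonyloxy)phenyl]chroman-4-one
Conditions: MsCl (2.2 equiv), pyridine, CH2Cl2, 0 °C
Reagents that add atoms: methanesulfonyl chloride, CS(=O)(=O)Cl
Why: Sulfonylation of the two free catechol hydroxyls; the 5-OH is tied up in a hydrogen bond to the carbonyl and does not react at 0 °C, and mesylation shuts off quinone-methide racemisation through the 4'-phenolate.

Step 3
Reactants: 3 (2S)-7-(benzyloxy)-5-hydroxy-2-[3,4-bis(methylsulfonyloxy)phenyl]chroman-4-one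
Product: 4 (2S)-7-(benzyloxy)-5-methoxy-2-[3,4-bis(methylsulfonyloxy)phenyl]chroman-4-one
Conditions: MeI, Ag2O, CH2Cl2, 35 °C, dark
Reagents that add atoms: iodomethane, CI
Why: Purdie methylation; silver oxide activates iodomethane and takes up HI without forming a free ketone enolate, so the chelated phenol is alkylated while retro-oxa-Michael opening is avoided and 2S is kept.

Step 4
Reactants: 4 (2S)-7-(benzyloxy)-5-methoxy-2-[3,4-bis(methylsulfonyloxy)phenyl]chroman-4-one
Product: 7 methyl (2S,3S)-6-(benzyloxy)-2-[3,4-bis(methylsulfonyloxy)phenyl]-4-methoxy-2,3-dihydrobenzofuran-3-carboxylate, via C4 methyl enol ether 5 (not isolated), via C3 aryl-λ3-iodane ketal 6 (not isolated)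
Conditions: PhI(OAc)2 (1.2 equiv), conc. H2SO4, HC(OMe)3, 20 °C
Reagents that add atoms: trimethyl orthoformate, COC(OC)OC; (diacetoxyiodo)benzene, CC(=O)OI(OC(C)=O)c1ccccc1 (its atoms stay only in intermediate 6)
Why: Acid and orthoformate convert the ketone into enol ether 5; trivalent iodine attacks C3 on the face away from the 2-aryl group and methanol caps C4, giving the trans-diequatorial iodane ketal 6. The C4–C4a bond lies anti-periplanar to the C3–I bond, so C4a migrates from C4 to C3 as iodobenzene departs, and the dimethoxycarbenium ion left at the former C4 loses a methyl group to acetate to give the methyl ester. The closest known reaction type is the oxidative ring contraction of flavanones to methyl trans-2-aryl-2,3-dihydrobenzofuran-3-carboxylates by trivalent iodine (or trivalent thallium) in trimethyl orthoformate, a semipinacol-type 1,2-aryl shift. The five-membered ring is closed by contraction of the six-membered ring through this shift, not by a cyclisation. The new centre C3 is set by inversion at the iodine-bearing carbon, which places the ester trans to the 2-aryl group (3S); trans is also the thermodynamic isomer, so any cis ester can be equilibrated. C2 is not involved and keeps the configuration of eriodictyol. The step needs the benzo-ring shift to beat migration of the 2-aryl group (isoflavone) and loss of HI (flavone); the 5-methoxy, 7-benzyloxy and ring oxygen donors ortho and para to C4a raise its migratory aptitude. The two mesylates deactivate the 2-aryl ring toward migration, toward the oxidant and toward acid ionisation of C2–O1.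

Step 5
Reactants: 7 methyl (2S,3S)-6-(benzyloxy)-2-[3,4-bis(methylsulfonyloxy)phenyl]-4-methoxy-2,3-dihydrobenzofuran-3-carboxylate
Product: 8 (2S,3S)-6-(benzyloxy)-2-[3,4-bis(methylsulfonyloxy)phenyl]-4-methoxy-2,3-dihydrobenzofuran-3-carboxylic acid
Conditions: Me3SnOH, 1,2-dichloroethane, 80 °C; then 1 M HCl
Reagents that add atoms: trimethyltin hydroxide, C[Sn](C)(C)O
Why: Mild tin-hydroxide hydrolysis of a hindered methyl ester; aryl mesylates and the benzyl ether are inert, and C3 stays trans because that is the stable epimer.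

Step 6
Reactants: 8 (2S,3S)-6-(benzyloxy)-2-[3,4-bis(methylsulfonyloxy)phenyl]-4-methoxy-2,3-dihydrobenzofuran-3-carboxylic acid
Product: 9 1,3-dioxoisoindolin-2-yl (2S,3S)-6-(benzyloxy)-2-[3,4-bis(methylsulfonyloxy)phenyl]-4-methoxy-2,3-dihydrobenzofuran-3-carboxylate
Conditions: N-hydroxyphthalimide, DIC, DMAP (cat.), CH2Cl2, rt
Reagents that add atoms: N-hydroxyphthalimide, O=C1c2ccccc2C(=O)N1O
Why: Steglich-type carbodiimide esterification to the redox-active N-acyloxyphthalimide; neutral conditions leave both stereocentres untouched.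

Step 7
Reactants: 9 1,3-dioxoisoindolin-2-yl (2S,3S)-6-(benzyloxy)-2-[3,4-bis(methylsulfonyloxy)phenyl]-4-methoxy-2,3-dihydrobenzofuran-3-carboxylate; 10 1-bromo-3,5-dimethoxybenzene
Product: 13 (2S,3S)-6-(benzyloxy)-3-(3,5-dimethoxyphenyl)-4-methoxy-2-[3,4-bis(methylsulfonyloxy)phenyl]-2,3-dihydrobenzofuran, via (3,5-dimethoxyphenyl)magnesium bromide 11 (not isolated), via (3,5-dimethoxyphenyl)zinc chloride 12 (not isolated)
Conditions: 10, Mg, LiCl, THF; ZnCl2; then 9, NiCl2·glyme (20 mol %), 4,4'-di-tert-butyl-2,2'-bipyridine (dtbbpy, 40 mol %), THF/DMF, rt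
Reagents that add atoms: magnesium, [Mg]; zinc chloride, Cl[Zn]Cl (their atoms stay only in intermediates 11 and 12)
Why: Nickel-catalysed decarboxylative Negishi-type arylation of a redox-active ester; electron transfer fragments 9 to CO2 and the benzylic C3 radical, which is captured by arylnickel and coupled on the face away from the C2 aryl group, so the new bond is trans (3S).

Step 8
Reactants: 13 (2S,3S)-6-(benzyloxy)-3-(3,5-dimethoxyphenyl)-4-methoxy-2-[3,4-bis(methylsulfonyloxy)phenyl]-2,3-dihydrobenzofuran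
Product: 14 (2S,3S)-3-(3,5-dimethoxyphenyl)-4-methoxy-2-[3,4-bis(methylsulfonyloxy)phenyl]-2,3-dihydrobenzofuran-6-ol
Conditions: H2 (1 atm), Pd/C, EtOAc, rt
Reagents that add atoms: none
Why: Hydrogenolysis of the aryl benzyl ether; the ring C2–O bond is flanked by an electron-poor aryl group and is cleaved far more slowly, and no alkene is present yet.

Step 9
Reactants: 14 (2S,3S)-3-(3,5-dimethoxyphenyl)-4-methoxy-2-[3,4-bis(methylsulfonyloxy)phenyl]-2,3-dihydrobenzofuran-6-ol
Product: 15 (2S,3S)-3-(3,5-dimethoxyphenyl)-4-methoxy-2-[3,4-bis(methylsulfonyloxy)phenyl]-2,3-dihydrobenzofuran-6-yl trifluoromethanesulfonate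
Conditions: Tf2O, pyridine, CH2Cl2, 0 °C
Reagents that add atoms: trifluoromethanesulfonic anhydride, O=S(=O)(OS(=O)(=O)C(F)(F)F)C(F)(F)F
Why: Standard triflation of a phenol; it turns the eriodictyol 7-oxygen into a leaving group that palladium distinguishes from the mesylates.

Step 10
Reactants: 15 (2S,3S)-3-(3,5-dimethoxyphenyl)-4-methoxy-2-[3,4-bis(methylsulfonyloxy)phenyl]-2,3-dihydrobenzofuran-6-yl trifluoromethanesulfonate
Product: 16 (2S,3S)-3-(3,5-dimethoxyphenyl)-4-methoxy-2-[3,4-bis(methylsulfonyloxy)phenyl]-6-(4,4,5,5-tetramethyl-1,3,2-dioxaborolan-2-yl)-2,3-dihydrobenzofuran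
Conditions: B2pin2, PdCl2(dppf) (5 mol %), KOAc, 1,4-dioxane, 80 °C
Reagents that add atoms: bis(pinacolato)diboron, CC1(C)OB(OC1(C)C)B1OC(C)(C)C(C)(C)O1
Why: Miyaura borylation; with a ferrocenyl bisphosphine palladium inserts into the aryl triflate and not into aryl mesylates, and the weak acetate base leaves the sulfonates alone.

Step 11
Reactants: 16 (2S,3S)-3-(3,5-dimethoxyphenyl)-4-methoxy-2-[3,4-bis(methylsulfonyloxy)phenyl]-6-(4,4,5,5-tetramethyl-1,3,2-dioxaborolan-2-yl)-2,3-dihydrobenzofuran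
Product: 17 (2S,3S)-3-(3,5-dimethoxyphenyl)-6-iodo-4-methoxy-2-[3,4-bis(methylsulfonyloxy)phenyl]-2,3-dihydrobenzofuran
Conditions: CuI (10 mol %), 1,10-phenanthroline, KI, MeOH/H2O, air, 80 °C
Reagents that add atoms: potassium iodide, [K+].[I-]
Why: Copper-mediated iododeboronation of an arylboronic ester; iodine is delivered through an arylcopper species at the boron-bearing carbon only, which avoids electrophilic iodination at the activated C5' and C7' positions.

Step 12
Reactants: 18 4-hydroxyphenylboronic acid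
Product: 19 [4-(methylsulfonyloxy)phenyl]boronic acid
Conditions: MsCl, pyridine, THF, 0 °C; then 1 M HCl
Reagents that add atoms: methanesulfonyl chloride, CS(=O)(=O)Cl
Why: Sulfonylation of the phenol; any mixed boron anhydride is hydrolysed back to the boronic acid on acidic work-up.

Step 13
Reactants: 20 2,4,6-trihydroxyacetophenone
Product: 21 1-[4-(benzyloxy)-2,6-dihydroxyphenyl]ethanone
Conditions: BnBr (1.0 equiv), K2CO3 (1.0 equiv), DMF, 0 °C to rt
Reagents that add atoms: benzyl bromide, BrCc1ccccc1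
Why: Williamson etherification; the 4-OH is the only hydroxyl not hydrogen-bonded to the acetyl group and is the most acidic, so one equivalent of reagent goes there.

Step 14
Reactants: 21 1-[4-(benzyloxy)-2,6-dihydroxyphenyl]ethanone
Product: 22 1-[4-(benzyloxy)-2-hydroxy-6-methoxyphenyl]ethanone
Conditions: Me2SO4 (1.05 equiv), K2CO3, acetone, reflux
Reagents that add atoms: dimethyl sulfate, COS(=O)(=O)OC
Why: Williamson methylation of one of two equivalent ortho hydroxyls; the remaining one is then locked in a strong hydrogen bond to the carbonyl and resists a second alkylation.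

Step 15
Reactants: 22 1-[4-(benzyloxy)-2-hydroxy-6-methoxyphenyl]ethanone
Product: 24 7-(benzyloxy)-5-methoxy-4H-chromen-4-one, via enaminone 23 (not isolated)
Conditions: Me2NCH(OMe)2, toluene, 100 °C; then conc. HCl, CH2Cl2, 40 °C
Reagents that add atoms: N,N-dimethylformamide dimethyl acetal, COC(OC)N(C)C
Why: Enaminone chromone synthesis; condensation at the acetyl methyl group gives 23, and acid promotes 6-endo addition of the phenol and loss of dimethylamine.

Step 16
Reactants: 24 7-(benzyloxy)-5-methoxy-4H-chromen-4-one; 19 [4-(methylsulfonyloxy)phenyl]boronic acid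
Product: 25 (2R)-7-(benzyloxy)-5-methoxy-2-[4-(methylsulfonyloxy)phenyl]chroman-4-one
Conditions: 19 (excess), [RhOH(cod)]2 (cat.), (R)-2,2'-bis[bis(3,4,5-trifluorophenyl)phosphino]-6,6'-dimethoxy-1,1'-biphenyl, toluene/H2O, 50 °C
Reagents that add atoms: none
Why: Rhodium-catalysed asymmetric 1,4-addition of an arylboronic acid to a chromone (Hayashi–Miyaura addition); the arylrhodium adds to one enantioface of the C2=C3 bond under control of the atropisomeric electron-poor bisphosphine to set C2 as R, and the base-free medium keeps the flavanone from ring-opening.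

Step 17
Reactants: 25 (2R)-7-(benzyloxy)-5-methoxy-2-[4-(methylsulfonyloxy)phenyl]chroman-4-one
Product: 28 methyl (2R,3R)-6-(benzyloxy)-4-methoxy-2-[4-(methylsulfonyloxy)phenyl]-2,3-dihydrobenzofuran-3-carboxylate, via C4 methyl enol ether 26 (not isolated), via C3 aryl-λ3-iodane ketal 27 (not isolated)
Conditions: PhI(OAc)2 (1.2 equiv), conc. H2SO4, HC(OMe)3, 20 °C
Reagents that add atoms: trimethyl orthoformate, COC(OC)OC; (diacetoxyiodo)benzene, CC(=O)OI(OC(C)=O)c1ccccc1 (its atoms stay only in intermediate 27)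
Why: The same trivalent-iodine oxidative ring contraction as in step 4, in the mirror-image series; C4a shifts from C4 to C3 with inversion at the iodine-bearing carbon, so the ester is trans to the 2-aryl group (3R) and C2 stays R.

Step 18
Reactants: 28 methyl (2R,3R)-6-(benzyloxy)-4-methoxy-2-[4-(methylsulfonyloxy)phenyl]-2,3-dihydrobenzofuran-3-carboxylate
Product: 29 methyl (2R,3R)-6-hydroxy-4-methoxy-2-[4-(methylsulfonyloxy)phenyl]-2,3-dihydrobenzofuran-3-carboxylate
Conditions: H2 (1 atm), Pd/C, EtOAc, rt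
Reagents that add atoms: none
Why: Hydrogenolysis of the benzyl ether before any alkene is present; ester, mesylate and the ring C2–O bond next to an electron-poor aryl group survive.

Step 19
Reactants: 29 methyl (2R,3R)-6-hydroxy-4-methoxy-2-[4-(methylsulfonyloxy)phenyl]-2,3-dihydrobenzofuran-3-carboxylate
Product: 30 methyl (2R,3R)-4-methoxy-2-[4-(methylsulfonyloxy)phenyl]-6-(trifluoromethylsulfonyloxy)-2,3-dihydrobenzofuran-3-carboxylate
Conditions: Tf2O, pyridine, CH2Cl2, 0 °C
Reagents that add atoms: trifluoromethanesulfonic anhydride, O=S(=O)(OS(=O)(=O)C(F)(F)F)C(F)(F)F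
Why: Standard phenol triflation; pyridine is too weak a base to disturb the ester α-centre.

Step 20
Reactants: 30 methyl (2R,3R)-4-methoxy-2-[4-(methylsulfonyloxy)phenyl]-6-(trifluoromethylsulfonyloxy)-2,3-dihydrobenzofuran-3-carboxylate; 31 (E)-2-(4-methoxyphenyl)vinylboronic acid pinacol ester
Product: 32 methyl (2R,3R)-4-methoxy-6-[(E)-2-(4-methoxyphenyl)ethenyl]-2-[4-(methylsulfonyloxy)phenyl]-2,3-dihydrobenzofuran-3-carboxylate
Conditions: PdCl2(dppf) (5 mol %), K3PO4, 1,4-dioxane/H2O, 80 °C
Reagents that add atoms: none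
Why: Suzuki–Miyaura coupling of an aryl triflate with an alkenylboronate; it proceeds with retention of the E geometry and leaves the aryl mesylate alone, and any epimerisation at C3 by the base returns the stable trans ester.

Step 21
Reactants: 32 methyl (2R,3R)-4-methoxy-6-[(E)-2-(4-methoxyphenyl)ethenyl]-2-[4-(methylsulfonyloxy)phenyl]-2,3-dihydrobenzofuran-3-carboxylate
Product: 33 (2R,3R)-4-methoxy-6-[(E)-2-(4-methoxyphenyl)ethenyl]-2-[4-(methylsulfonyloxy)phenyl]-2,3-dihydrobenzofuran-3-carboxylic acid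
Conditions: Me3SnOH, 1,2-dichloroethane, 80 °C; then 1 M HCl
Reagents that add atoms: trimethyltin hydroxide, C[Sn](C)(C)O
Why: Tin-hydroxide hydrolysis of the methyl ester under near-neutral conditions; the mesylate and the stilbene are not affected.

Step 22
Reactants: 33 (2R,3R)-4-methoxy-6-[(E)-2-(4-methoxyphenyl)ethenyl]-2-[4-(methylsulfonyloxy)phenyl]-2,3-dihydrobenzofuran-3-carboxylic acid
Product: 34 1,3-dioxoisoindolin-2-yl (2R,3R)-4-methoxy-6-[(E)-2-(4-methoxyphenyl)ethenyl]-2-[4-(methylsulfonyloxy)phenyl]-2,3-dihydrobenzofuran-3-carboxylate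
Conditions: N-hydroxyphthalimide, DIC, DMAP (cat.), CH2Cl2, rt
Reagents that add atoms: N-hydroxyphthalimide, O=C1c2ccccc2C(=O)N1O
Why: Steglich-type esterification to the redox-active ester under neutral conditions.

Step 23
Reactants: 34 1,3-dioxoisoindolin-2-yl (2R,3R)-4-methoxy-6-[(E)-2-(4-methoxyphenyl)ethenyl]-2-[4-(methylsulfonyloxy)phenyl]-2,3-dihydrobenzofuran-3-carboxylate; 17 (2S,3S)-3-(3,5-dimethoxyphenyl)-6-iodo-4-methoxy-2-[3,4-bis(methylsulfonyloxy)phenyl]-2,3-dihydrobenzofuran
Product: 35 (2S,3S)-3-(3,5-dimethoxyphenyl)-4-methoxy-6-{(2R,3R)-4-methoxy-6-[(E)-2-(4-methoxyphenyl)ethenyl]-2-[4-(methylsulfonyloxy)phenyl]-2,3-dihydrobenzofuran-3-yl}-2-[3,4-bis(methylsulfonyloxy)phenyl]-2,3-dihydrobenzofuran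
Conditions: NiBr2·glyme (10 mol %), dtbbpy (10 mol %), Zn, DMA, rt
Reagents that add atoms: none
Why: Nickel-catalysed reductive cross-electrophile coupling of an N-acyloxyphthalimide with an aryl iodide; zerovalent nickel inserts into the C–I bond, zinc-driven electron transfer fragments 34 to CO2 and the C3 radical, and reductive elimination forms C3–C6' anti to the C2 aryl group (3R), while aryl mesylates and the stilbene are spectators at room temperature.

Step 24
Reactants: 35 (2S,3S)-3-(3,5-dimethoxyphenyl)-4-methoxy-6-{(2R,3R)-4-methoxy-6-[(E)-2-(4-methoxyphenyl)ethenyl]-2-[4-(methylsulfonyloxy)phenyl]-2,3-dihydrobenzofuran-3-yl}-2-[3,4-bis(methylsulfonyloxy)phenyl]-2,3-dihydrobenzofuran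
Product: 36 5-[(2S,3S)-4-hydroxy-6-{(2R,3R)-4-hydroxy-6-[(E)-2-(4-hydroxyphenyl)ethenyl]-2-[4-(methylsulfonyloxy)phenyl]-2,3-dihydrobenzofuran-3-yl}-2-[3,4-bis(methylsulfonyloxy)phenyl]-2,3-dihydrobenzofuran-3-yl]benzene-1,3-diol
Conditions: BBr3 (excess), CH2Cl2, −78 to 0 °C, dilute; then MeOH/H2O
Reagents that add atoms: none
Why: Lewis-acid cleavage of five aryl methyl ethers (bromide attacks the methyl group of each boron-complexed ether); sulfonate esters are inert, the mesylated 2-aryl groups disfavour ionisation of the benzylic C2–O bonds, and no stereocentre is touched.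

Step 25
Reactants: 36 5-[(2S,3S)-4-hydroxy-6-{(2R,3R)-4-hydroxy-6-[(E)-2-(4-hydroxyphenyl)ethenyl]-2-[4-(methylsulfonyloxy)phenyl]-2,3-dihydrobenzofuran-3-yl}-2-[3,4-bis(methylsulfonyloxy)phenyl]-2,3-dihydrobenzofuran-3-yl]benzene-1,3-diol
Product: 37 CNP0107857.3, 4-[(2S,3S)-3-(3,5-dihydroxyphenyl)-4-hydroxy-6-{(2R,3R)-4-hydroxy-2-(4-hydroxyphenyl)-6-[(E)-2-(4-hydroxyphenyl)ethenyl]-2,3-dihydrobenzofuran-3-yl}-2,3-dihydrobenzofuran-2-yl]benzene-1,2-diol
Conditions: KOH, degassed MeOH/H2O, 50 °C, argon; then aq. HCl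
Reagents that add atoms: none
Why: Alkaline hydrolysis of three aryl mesylates by attack of hydroxide at sulfur, so the aryl C–O bonds and all four stereocentres are untouched; the phenolate-bearing benzo rings make the ring oxygens poor leaving groups, and exclusion of air protects the catechol.

## Compound list

1 | (2S)-eriodictyol, (2S)-2-(3,4-dihydroxyphenyl)-5,7-dihydroxychroman-4-one | Oc1cc(O)c2c(c1)O[C@H](c1ccc(O)c(O)c1)CC2=O | starting material
2 | (2S)-7-(benzyloxy)-2-(3,4-dihydroxyphenyl)-5-hydroxychroman-4-one | c1ccccc1COc1cc(O)c2c(c1)O[C@H](c1ccc(O)c(O)c1)CC2=O | intermediate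
3 | (2S)-7-(benzyloxy)-5-hydroxy-2-[3,4-bis(methylsulfonyloxy)phenyl]chroman-4-one | c1ccccc1COc1cc(O)c2c(c1)O[C@H](c1ccc(OS(C)(=O)=O)c(OS(C)(=O)=O)c1)CC2=O | intermediate
4 | (2S)-7-(benzyloxy)-5-methoxy-2-[3,4-bis(methylsulfonyloxy)phenyl]chroman-4-one | c1ccccc1COc1cc(OC)c2c(c1)O[C@H](c1ccc(OS(C)(=O)=O)c(OS(C)(=O)=O)c1)CC2=O | intermediate
5 | (2S)-7-(benzyloxy)-4,5-dimethoxy-2-[3,4-bis(methylsulfonyloxy)phenyl]-2H-chromene | c1ccccc1COc1cc(OC)c2c(c1)O[C@H](c1ccc(OS(C)(=O)=O)c(OS(C)(=O)=O)c1)C=C2OC | intermediate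
6 | (2R,3R)-3-[acetoxy(phenyl)-λ3-iodanyl]-7-(benzyloxy)-4,4,5-trimethoxy-2-[3,4-bis(methylsulfonyloxy)phenyl]chromane (2-aryl and 3-iodanyl trans) | c1ccccc1COc1cc(OC)c2c(c1)O[C@H](c1ccc(OS(C)(=O)=O)c(OS(C)(=O)=O)c1)[C@@H](I(OC(C)=O)c1ccccc1)C2(OC)OC | intermediate
7 | methyl (2S,3S)-6-(benzyloxy)-2-[3,4-bis(methylsulfonyloxy)phenyl]-4-methoxy-2,3-dihydrobenzofuran-3-carboxylate (trans) | c1ccccc1COc1cc(OC)c2c(c1)O[C@H](c1ccc(OS(C)(=O)=O)c(OS(C)(=O)=O)c1)[C@H]2C(=O)OC | intermediate
8 | (2S,3S)-6-(benzyloxy)-2-[3,4-bis(methylsulfonyloxy)phenyl]-4-methoxy-2,3-dihydrobenzofuran-3-carboxylic acid | c1ccccc1COc1cc(OC)c2c(c1)O[C@H](c1ccc(OS(C)(=O)=O)c(OS(C)(=O)=O)c1)[C@H]2C(=O)O | intermediate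
9 | 1,3-dioxoisoindolin-2-yl (2S,3S)-6-(benzyloxy)-2-[3,4-bis(methylsulfonyloxy)phenyl]-4-methoxy-2,3-dihydrobenzofuran-3-carboxylate | c1ccccc1COc1cc(OC)c2c(c1)O[C@H](c1ccc(OS(C)(=O)=O)c(OS(C)(=O)=O)c1)[C@H]2C(=O)ON1C(=O)c2ccccc2C1=O | intermediate
10 | 1-bromo-3,5-dimethoxybenzene | COc1cc(Br)cc(OC)c1 | starting material
11 | (3,5-dimethoxyphenyl)magnesium bromide | COc1cc([Mg]Br)cc(OC)c1 | intermediate
12 | (3,5-dimethoxyphenyl)zinc chloride | COc1cc([Zn]Cl)cc(OC)c1 | intermediate
13 | (2S,3S)-6-(benzyloxy)-3-(3,5-dimethoxyphenyl)-4-methoxy-2-[3,4-bis(methylsulfonyloxy)phenyl]-2,3-dihydrobenzofuran | c1ccccc1COc1cc(OC)c2c(c1)O[C@H](c1ccc(OS(C)(=O)=O)c(OS(C)(=O)=O)c1)[C@H]2c1cc(OC)cc(OC)c1 | intermediate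
14 | (2S,3S)-3-(3,5-dimethoxyphenyl)-4-methoxy-2-[3,4-bis(methylsulfonyloxy)phenyl]-2,3-dihydrobenzofuran-6-ol | Oc1cc(OC)c2c(c1)O[C@H](c1ccc(OS(C)(=O)=O)c(OS(C)(=O)=O)c1)[C@H]2c1cc(OC)cc(OC)c1 | intermediate
15 | (2S,3S)-3-(3,5-dimethoxyphenyl)-4-methoxy-2-[3,4-bis(methylsulfonyloxy)phenyl]-2,3-dihydrobenzofuran-6-yl trifluoromethanesulfonate | O=S(=O)(Oc1cc(OC)c2c(c1)O[C@H](c1ccc(OS(C)(=O)=O)c(OS(C)(=O)=O)c1)[C@H]2c1cc(OC)cc(OC)c1)C(F)(F)F | intermediate
16 | (2S,3S)-3-(3,5-dimethoxyphenyl)-4-methoxy-2-[3,4-bis(methylsulfonyloxy)phenyl]-6-(4,4,5,5-tetramethyl-1,3,2-dioxaborolan-2-yl)-2,3-dihydrobenzofuran | CC1(C)OB(OC1(C)C)c1cc(OC)c2c(c1)O[C@H](c1ccc(OS(C)(=O)=O)c(OS(C)(=O)=O)c1)[C@H]2c1cc(OC)cc(OC)c1 | intermediate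
17 | (2S,3S)-3-(3,5-dimethoxyphenyl)-6-iodo-4-methoxy-2-[3,4-bis(methylsulfonyloxy)phenyl]-2,3-dihydrobenzofuran | Ic1cc(OC)c2c(c1)O[C@H](c1ccc(OS(C)(=O)=O)c(OS(C)(=O)=O)c1)[C@H]2c1cc(OC)cc(OC)c1 | intermediate
18 | 4-hydroxyphenylboronic acid | OB(O)c1ccc(O)cc1 | starting material
19 | [4-(methylsulfonyloxy)phenyl]boronic acid | CS(=O)(=O)Oc1ccc(B(O)O)cc1 | intermediate
20 | 2,4,6-trihydroxyacetophenone | CC(=O)c1c(O)cc(O)cc1O | starting material
21 | 1-[4-(benzyloxy)-2,6-dihydroxyphenyl]ethanone | CC(=O)c1c(O)cc(OCc2ccccc2)cc1O | intermediate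
22 | 1-[4-(benzyloxy)-2-hydroxy-6-methoxyphenyl]ethanone | CC(=O)c1c(O)cc(OCc2ccccc2)cc1OC | intermediate
23 | (E)-1-[4-(benzyloxy)-2-hydroxy-6-methoxyphenyl]-3-(dimethylamino)prop-2-en-1-one | CN(C)/C=C/C(=O)c1c(O)cc(OCc2ccccc2)cc1OC | intermediate
24 | 7-(benzyloxy)-5-methoxy-4H-chromen-4-one | O=c1ccoc2cc(OCc3ccccc3)cc(OC)c12 | intermediate
25 | (2R)-7-(benzyloxy)-5-methoxy-2-[4-(methylsulfonyloxy)phenyl]chroman-4-one | c1ccccc1COc1cc(OC)c2c(c1)O[C@@H](c1ccc(OS(C)(=O)=O)cc1)CC2=O | intermediate
26 | (2R)-7-(benzyloxy)-4,5-dimethoxy-2-[4-(methylsulfonyloxy)phenyl]-2H-chromene | c1ccccc1COc1cc(OC)c2c(c1)O[C@@H](c1ccc(OS(C)(=O)=O)cc1)C=C2OC | intermediate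
27 | (2S,3S)-3-[acetoxy(phenyl)-λ3-iodanyl]-7-(benzyloxy)-4,4,5-trimethoxy-2-[4-(methylsulfonyloxy)phenyl]chromane (2-aryl and 3-iodanyl trans) | c1ccccc1COc1cc(OC)c2c(c1)O[C@@H](c1ccc(OS(C)(=O)=O)cc1)[C@H](I(OC(C)=O)c1ccccc1)C2(OC)OC | intermediate
28 | methyl (2R,3R)-6-(benzyloxy)-4-methoxy-2-[4-(methylsulfonyloxy)phenyl]-2,3-dihydrobenzofuran-3-carboxylate (trans) | c1ccccc1COc1cc(OC)c2c(c1)O[C@@H](c1ccc(OS(C)(=O)=O)cc1)[C@@H]2C(=O)OC | intermediate
29 | methyl (2R,3R)-6-hydroxy-4-methoxy-2-[4-(methylsulfonyloxy)phenyl]-2,3-dihydrobenzofuran-3-carboxylate | Oc1cc(OC)c2c(c1)O[C@@H](c1ccc(OS(C)(=O)=O)cc1)[C@@H]2C(=O)OC | intermediate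
30 | methyl (2R,3R)-4-methoxy-2-[4-(methylsulfonyloxy)phenyl]-6-(trifluoromethylsulfonyloxy)-2,3-dihydrobenzofuran-3-carboxylate | O=S(=O)(Oc1cc(OC)c2c(c1)O[C@@H](c1ccc(OS(C)(=O)=O)cc1)[C@@H]2C(=O)OC)C(F)(F)F | intermediate
31 | (E)-2-(4-methoxyphenyl)vinylboronic acid pinacol ester | COc1ccc(/C=C/B2OC(C)(C)C(C)(C)O2)cc1 | starting material
32 | methyl (2R,3R)-4-methoxy-6-[(E)-2-(4-methoxyphenyl)ethenyl]-2-[4-(methylsulfonyloxy)phenyl]-2,3-dihydrobenzofuran-3-carboxylate | COc1ccc(/C=C/c2cc(OC)c3c(c2)O[C@@H](c2ccc(OS(C)(=O)=O)cc2)[C@@H]3C(=O)OC)cc1 | intermediate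
33 | (2R,3R)-4-methoxy-6-[(E)-2-(4-methoxyphenyl)ethenyl]-2-[4-(methylsulfonyloxy)phenyl]-2,3-dihydrobenzofuran-3-carboxylic acid | COc1ccc(/C=C/c2cc(OC)c3c(c2)O[C@@H](c2ccc(OS(C)(=O)=O)cc2)[C@@H]3C(=O)O)cc1 | intermediate
34 | 1,3-dioxoisoindolin-2-yl (2R,3R)-4-methoxy-6-[(E)-2-(4-methoxyphenyl)ethenyl]-2-[4-(methylsulfonyloxy)phenyl]-2,3-dihydrobenzofuran-3-carboxylate | COc1ccc(/C=C/c2cc(OC)c3c(c2)O[C@@H](c2ccc(OS(C)(=O)=O)cc2)[C@@H]3C(=O)ON2C(=O)c3ccccc3C2=O)cc1 | intermediate
35 | (2S,3S)-3-(3,5-dimethoxyphenyl)-4-methoxy-6-{(2R,3R)-4-methoxy-6-[(E)-2-(4-methoxyphenyl)ethenyl]-2-[4-(methylsulfonyloxy)phenyl]-2,3-dihydrobenzofuran-3-yl}-2-[3,4-bis(methylsulfonyloxy)phenyl]-2,3-dihydrobenzofuran | COc1ccc(/C=C/c2cc(OC)c3c(c2)O[C@@H](c2ccc(OS(C)(=O)=O)cc2)[C@@H]3c2cc(OC)c3c(c2)O[C@H](c2ccc(OS(C)(=O)=O)c(OS(C)(=O)=O)c2)[C@H]3c2cc(OC)cc(OC)c2)cc1 | intermediate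
36 | 5-[(2S,3S)-4-hydroxy-6-{(2R,3R)-4-hydroxy-6-[(E)-2-(4-hydroxyphenyl)ethenyl]-2-[4-(methylsulfonyloxy)phenyl]-2,3-dihydrobenzofuran-3-yl}-2-[3,4-bis(methylsulfonyloxy)phenyl]-2,3-dihydrobenzofuran-3-yl]benzene-1,3-diol | Oc1ccc(/C=C/c2cc(O)c3c(c2)O[C@@H](c2ccc(OS(C)(=O)=O)cc2)[C@@H]3c2cc(O)c3c(c2)O[C@H](c2ccc(OS(C)(=O)=O)c(OS(C)(=O)=O)c2)[C@H]3c2cc(O)cc(O)c2)cc1 | intermediate
37 | CNP0107857.3, 4-[(2S,3S)-3-(3,5-dihydroxyphenyl)-4-hydroxy-6-{(2R,3R)-4-hydroxy-2-(4-hydroxyphenyl)-6-[(E)-2-(4-hydroxyphenyl)ethenyl]-2,3-dihydrobenzofuran-3-yl}-2,3-dihydrobenzofuran-2-yl]benzene-1,2-diol | Oc1ccc(/C=C/c2cc(O)c3c(c2)O[C@@H](c2ccc(O)cc2)[C@@H]3c2cc(O)c3c(c2)O[C@H](c2ccc(O)c(O)c2)[C@H]3c2cc(O)cc(O)c2)cc1 | target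

## Step count and least certain steps

Total: 25 steps. Longest linear sequence: 14 steps (1 to 37 through steps 1–11 and 23–25). The ring A branch from 20 runs 13 steps (13–25).

**Step 4 (key step).**
- *What may go wrong:* electrophilic attack of the iodine reagent on the very electron-rich trioxygenated benzo ring instead of the enol ether; loss of HI from the iodane to give the flavone; simple 3-methoxylation; acid-induced epimerisation at C2.
- *Fallback:* the same C4a-to-C3 shift by a Wolff rearrangement. It sets out from 4 and returns at 7.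
  - Condensation of 4 with N,N-dimethylformamide dimethyl acetal would give the enaminone (2R,3E)-7-(benzyloxy)-3-[(dimethylamino)methylidene]-5-methoxy-2-[3,4-bis(methylsulfonyloxy)phenyl]chroman-4-one F1.
  - Diazo transfer with tosyl azide would give the diazoketone (2R)-7-(benzyloxy)-3-diazo-5-methoxy-2-[3,4-bis(methylsulfonyloxy)phenyl]chroman-4-one F2. The spatial arrangement at C2 is unchanged from 4; only the descriptor changes with the priorities.
  - Irradiation of F2 in methanol expels nitrogen, C4a migrates to the carbene carbon, and methanol adds to the ketene. This gives 7 together with its cis epimer, methyl (2S,3R)-6-(benzyloxy)-2-[3,4-bis(methylsulfonyloxy)phenyl]-4-methoxy-2,3-dihydrobenzofuran-3-carboxylate F3.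
  - DBU would equilibrate F3 to 7.

**Step 3.**
- *What may go wrong:* slow alkylation of the hydrogen-bonded phenol, and loss of optical purity through retro-oxa-Michael opening to the chalcone if any enolate forms.
- *Fallback:* postpone the methylation until the flavanone is gone. It sets out from 3 and returns at 7.
  - Acetylation of 3 (Ac2O, pyridine, DMAP) would give (2S)-7-(benzyloxy)-2-[3,4-bis(methylsulfonyloxy)phenyl]-4-oxochroman-5-yl acetate F4.
  - Ring contraction under the conditions of step 4 would give methyl (2S,3S)-4-acetoxy-6-(benzyloxy)-2-[3,4-bis(methylsulfonyloxy)phenyl]-2,3-dihydrobenzofuran-3-carboxylate F5.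
  - Methanolysis (K2CO3, MeOH, 0 °C) would give methyl (2S,3S)-6-(benzyloxy)-4-hydroxy-2-[3,4-bis(methylsulfonyloxy)phenyl]-2,3-dihydrobenzofuran-3-carboxylate F6.
  - MeI and K2CO3 would methylate F6 to 7. The dihydrobenzofuran has no low-energy ring-opening path under mild base.

**Step 23.**
- *What may go wrong:* slow capture of the hindered, stabilised C3 radical by nickel, leading to reduction or dimerisation; homocoupling of the aryl iodide; slow insertion of nickel into an aryl mesylate.
- *Fallback:* change the polarity of the aryl partner. It sets out from 17 and 34 and returns at 35.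
  - Zinc dust and LiCl in THF would insert into 17 to give [(2S,3S)-3-(3,5-dimethoxyphenyl)-4-methoxy-2-[3,4-bis(methylsulfonyloxy)phenyl]-2,3-dihydrobenzofuran-6-yl]zinc iodide F7.
  - F7 would be coupled with 34 under the redox-neutral nickel conditions of step 7 (NiCl2·glyme, dtbbpy, THF/DMF). This removes the heterogeneous reductant and the cross-selectivity problem, at the price of using F7 in excess.

**Step 24.**
- *What may go wrong:* acid-promoted oligomerisation or hydrobromination of the electron-rich stilbene; ionisation of a benzylic C2–O bond; incomplete cleavage of the hindered C4 and C4' ethers.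
- *Fallback:* demethylate before the stilbene exists. It sets out from 30 and 17 and returns at 36.
  - Me3SnOH on 30 would give (2R,3R)-4-methoxy-2-[4-(methylsulfonyloxy)phenyl]-6-(trifluoromethylsulfonyloxy)-2,3-dihydrobenzofuran-3-carboxylic acid F8.
  - N-hydroxyphthalimide and DIC would give its 1,3-dioxoisoindolin-2-yl ester F9.
  - Coupling of F9 with 17 as in step 23 would give (2R,3R)-3-[(2S,3S)-3-(3,5-dimethoxyphenyl)-4-methoxy-2-[3,4-bis(methylsulfonyloxy)phenyl]-2,3-dihydrobenzofuran-6-yl]-4-methoxy-2-[4-(methylsulfonyloxy)phenyl]-2,3-dihydrobenzofuran-6-yl trifluoromethanesulfonate F10. The bipyridine–nickel catalyst is expected to take the iodide and leave the triflate.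
  - BBr3 would give the tetraphenol (2R,3R)-3-[(2S,3S)-3-(3,5-dihydroxyphenyl)-4-hydroxy-2-[3,4-bis(methylsulfonyloxy)phenyl]-2,3-dihydrobenzofuran-6-yl]-4-hydroxy-2-[4-(methylsulfonyloxy)phenyl]-2,3-dihydrobenzofuran-6-yl trifluoromethanesulfonate F11.
  - Suzuki–Miyaura coupling of F11 (PdCl2(dppf), K3PO4) with 4-[(E)-2-(4,4,5,5-tetramethyl-1,3,2-dioxaborolan-2-yl)ethenyl]phenol F12 would give 36. F12 would be made from 4-ethynylphenol and pinacolborane with Cp2ZrHCl.

## Further compounds

F1 | step 4 | (2R,3E)-7-(benzyloxy)-3-[(dimethylamino)methylidene]-5-methoxy-2-[3,4-bis(methylsulfonyloxy)phenyl]chroman-4-one | c1ccccc1COc1cc(OC)c2c(c1)O[C@H](c1ccc(OS(C)(=O)=O)c(OS(C)(=O)=O)c1)/C(=C\N(C)C)C2=O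
F2 | step 4 | (2R)-7-(benzyloxy)-3-diazo-5-methoxy-2-[3,4-bis(methylsulfonyloxy)phenyl]chroman-4-one | c1ccccc1COc1cc(OC)c2c(c1)O[C@H](c1ccc(OS(C)(=O)=O)c(OS(C)(=O)=O)c1)C(=[N+]=[N-])C2=O
F3 | step 4 | methyl (2S,3R)-6-(benzyloxy)-2-[3,4-bis(methylsulfonyloxy)phenyl]-4-methoxy-2,3-dihydrobenzofuran-3-carboxylate (cis) | c1ccccc1COc1cc(OC)c2c(c1)O[C@H](c1ccc(OS(C)(=O)=O)c(OS(C)(=O)=O)c1)[C@@H]2C(=O)OC
F4 | step 3 | (2S)-7-(benzyloxy)-2-[3,4-bis(methylsulfonyloxy)phenyl]-4-oxochroman-5-yl acetate | c1ccccc1COc1cc(OC(C)=O)c2c(c1)O[C@H](c1ccc(OS(C)(=O)=O)c(OS(C)(=O)=O)c1)CC2=O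
F5 | step 3 | methyl (2S,3S)-4-acetoxy-6-(benzyloxy)-2-[3,4-bis(methylsulfonyloxy)phenyl]-2,3-dihydrobenzofuran-3-carboxylate | c1ccccc1COc1cc(OC(C)=O)c2c(c1)O[C@H](c1ccc(OS(C)(=O)=O)c(OS(C)(=O)=O)c1)[C@H]2C(=O)OC
F6 | step 3 | methyl (2S,3S)-6-(benzyloxy)-4-hydroxy-2-[3,4-bis(methylsulfonyloxy)phenyl]-2,3-dihydrobenzofuran-3-carboxylate | c1ccccc1COc1cc(O)c2c(c1)O[C@H](c1ccc(OS(C)(=O)=O)c(OS(C)(=O)=O)c1)[C@H]2C(=O)OC
F7 | step 23 | [(2S,3S)-3-(3,5-dimethoxyphenyl)-4-methoxy-2-[3,4-bis(methylsulfonyloxy)phenyl]-2,3-dihydrobenzofuran-6-yl]zinc iodide | I[Zn]c1cc(OC)c2c(c1)O[C@H](c1ccc(OS(C)(=O)=O)c(OS(C)(=O)=O)c1)[C@H]2c1cc(OC)cc(OC)c1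
F8 | step 24 | (2R,3R)-4-methoxy-2-[4-(methylsulfonyloxy)phenyl]-6-(trifluoromethylsulfonyloxy)-2,3-dihydrobenzofuran-3-carboxylic acid | O=S(=O)(Oc1cc(OC)c2c(c1)O[C@@H](c1ccc(OS(C)(=O)=O)cc1)[C@@H]2C(=O)O)C(F)(F)F
F9 | step 24 | 1,3-dioxoisoindolin-2-yl (2R,3R)-4-methoxy-2-[4-(methylsulfonyloxy)phenyl]-6-(trifluoromethylsulfonyloxy)-2,3-dihydrobenzofuran-3-carboxylate | O=S(=O)(Oc1cc(OC)c2c(c1)O[C@@H](c1ccc(OS(C)(=O)=O)cc1)[C@@H]2C(=O)ON1C(=O)c2ccccc2C1=O)C(F)(F)F
F10 | step 24 | (2R,3R)-3-[(2S,3S)-3-(3,5-dimethoxyphenyl)-4-methoxy-2-[3,4-bis(methylsulfonyloxy)phenyl]-2,3-dihydrobenzofuran-6-yl]-4-methoxy-2-[4-(methylsulfonyloxy)phenyl]-2,3-dihydrobenzofuran-6-yl trifluoromethanesulfonate | O=S(=O)(Oc1cc(OC)c2c(c1)O[C@@H](c1ccc(OS(C)(=O)=O)cc1)[C@@H]2c1cc(OC)c2c(c1)O[C@H](c1ccc(OS(C)(=O)=O)c(OS(C)(=O)=O)c1)[C@H]2c1cc(OC)cc(OC)c1)C(F)(F)F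
F11 | step 24 | (2R,3R)-3-[(2S,3S)-3-(3,5-dihydroxyphenyl)-4-hydroxy-2-[3,4-bis(methylsulfonyloxy)phenyl]-2,3-dihydrobenzofuran-6-yl]-4-hydroxy-2-[4-(methylsulfonyloxy)phenyl]-2,3-dihydrobenzofuran-6-yl trifluoromethanesulfonate | O=S(=O)(Oc1cc(O)c2c(c1)O[C@@H](c1ccc(OS(C)(=O)=O)cc1)[C@@H]2c1cc(O)c2c(c1)O[C@H](c1ccc(OS(C)(=O)=O)c(OS(C)(=O)=O)c1)[C@H]2c1cc(O)cc(O)c1)C(F)(F)F
F12 | step 24 | 4-[(E)-2-(4,4,5,5-tetramethyl-1,3,2-dioxaborolan-2-yl)ethenyl]phenol | Oc1ccc(/C=C/B2OC(C)(C)C(C)(C)O2)cc1
A1 | alternative 1 | 3-[(E)-2-(4-methoxyphenyl)ethenyl]cyclobut-2-en-1-one | COc1ccc(/C=C/C2=CC(=O)C2)cc1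
A2 | alternative 1 | triisopropyl{[(3R,4R)-4-(tert-butyldimethylsilyloxy)-3-[(2S,3S)-2-(3,4-dimethoxyphenyl)-3-(3,5-dimethoxyphenyl)-4-methoxy-2,3-dihydrobenzofuran-6-yl]-4-(4-methoxyphenyl)but-1-yn-1-yl]oxy}silane | CC(C)[Si](C(C)C)(C(C)C)OC#C[C@@H](c1cc(OC)c2c(c1)O[C@H](c1ccc(OC)c(OC)c1)[C@H]2c1cc(OC)cc(OC)c1)[C@@H](O[Si](C)(C)C(C)(C)C)c1ccc(OC)cc1
A3 | alternative 1 | 2-[(1R,2R)-2-(tert-butyldimethylsilyloxy)-1-[(2S,3S)-2-(3,4-dimethoxyphenyl)-3-(3,5-dimethoxyphenyl)-4-methoxy-2,3-dihydrobenzofuran-6-yl]-2-(4-methoxyphenyl)ethyl]-5-[(E)-2-(4-methoxyphenyl)ethenyl]-3-(triisopropylsilyloxy)phenol | Oc1cc(/C=C/c2ccc(OC)cc2)cc(O[Si](C(C)C)(C(C)C)C(C)C)c1[C@@H](c1cc(OC)c2c(c1)O[C@H](c1ccc(OC)c(OC)c1)[C@H]2c1cc(OC)cc(OC)c1)[C@@H](O[Si](C)(C)C(C)(C)C)c1ccc(OC)cc1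
A4 | alternative 2 | [(3S,4S)-4-(3,4-dimethoxyphenyl)-3-(3,5-dimethoxyphenyl)-4-(ethynyloxy)but-1-yn-1-yl]trimethylsilane | C#CO[C@H](c1ccc(OC)c(OC)c1)[C@H](C#C[Si](C)(C)C)c1cc(OC)cc(OC)c1
A5 | alternative 2 | (2R,3R)-3-ethynyl-4-methoxy-2-(4-methoxyphenyl)-6-[(E)-2-(4-methoxyphenyl)ethenyl]-2,3-dihydrobenzofuran | COc1ccc(/C=C/c2cc(OC)c3c(c2)O[C@@H](c2ccc(OC)cc2)[C@@H]3C#C)cc1
A6 | alternative 2 | permethylated target skeleton with trimethylsilyl in place of the C4' oxygen, ring A (2R,3R), ring B (2S,3S) | COc1ccc(/C=C/c2cc(OC)c3c(c2)O[C@@H](c2ccc(OC)cc2)[C@@H]3c2cc([Si](C)(C)C)c3c(c2)O[C@H](c2ccc(OC)c(OC)c2)[C@H]3c2cc(OC)cc(OC)c2)cc1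
A7 | alternative 3 | 5-bromo-3-methoxy-2-(trimethylsilyl)phenyl trifluoromethanesulfonate | COc1cc(Br)cc(OS(=O)(=O)C(F)(F)F)c1[Si](C)(C)C
A8 | alternative 3 | 4-[(2S,3S)-3-[(2S,3S)-2-(3,4-dimethoxyphenyl)-3-(3,5-dimethoxyphenyl)-4-methoxy-2,3-dihydrobenzofuran-6-yl]oxiran-2-yl]phenyl trifluoromethanesulfonate (trans epoxide) | O1[C@@H](c2ccc(OS(=O)(=O)C(F)(F)F)cc2)[C@@H]1c1cc(OC)c2c(c1)O[C@H](c1ccc(OC)c(OC)c1)[C@H]2c1cc(OC)cc(OC)c1
A9 | alternative 3 | 4-[(2R,3R)-6-bromo-3-[(2S,3S)-2-(3,4-dimethoxyphenyl)-3-(3,5-dimethoxyphenyl)-4-methoxy-2,3-dihydrobenzofuran-6-yl]-4-methoxy-2,3-dihydrobenzofuran-2-yl]phenyl trifluoromethanesulfonate | Brc1cc(OC)c2c(c1)O[C@@H](c1ccc(OS(=O)(=O)C(F)(F)F)cc1)[C@@H]2c1cc(OC)c2c(c1)O[C@H](c1ccc(OC)c(OC)c1)[C@H]2c1cc(OC)cc(OC)c1
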